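All runs were computed for substances that don't exist; scatter was added.

**One-step expectation.** In a one-step, first-order world the percentage converted at a given time does not depend on the charge. I had two flasks under the same held gas: grey, which is the flask asked about, and blue, with twice the solid substrate.

| flask | solid substrate | gas phase | remark | time |
|---|---|---|---|---|
| grey | 0.30 M | 16 mM (held) | the very flask that is asked about, followed so far |  |
| blue | 0.60 M | 16 mM (held) | run made earlier |  |
| flask | 0.30 M | 16 mM (held) |  | 50 min |

| run | time / min | target / % | side product / % |
|---|---|---|---|
| grey | 5.00 | 43 | 49 |
| grey | 10.0 | 49 | 50 |
| grey | 15.0 | 48 | 54 |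
| grey | 20.0 | 47 | 56 |
| grey | 25.0 | 47 | 55 |
| blue | 4.00 | 21 | 23 |
| blue | 12.0 | 44 | 54 |
| blue | 25.0 | 49 | 54 |
| blue | 40.0 | 45 | 53 |
| blue | 50.0 | 46 | 53 |

(standard deviation of a reading: 1.5 percentage points)

1. the target standing at 50 min, as a percentage of the solid substrate charged
2. the side product standing at 50 min, as a percentage of the solid substrate charged

- in percentages every species weighs as the solid substrate in it: one self-condensation product counts as two
- as a solid, counted per litre of solution: solid substrate
- at the start none of the gas is dissolved
- candidate steps: starting material + dissolved gas -> target; 2 starting material -> self-condensation product; gas phase <-> dissolved gas; solid substrate <-> starting material; starting material -> side product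
- at the start none of the solid substrate is in solution

**Apparent contradiction.** Blue held 44.0% as products at 4.00 min, and grey held 92.0% at 5.00 min: similar times, yet about half the percentage.

**Counting charges.** Blue's charge is two grey charges, so blue had made 88.0% of a grey charge, close to the 92.0% read in grey. I read this as a zero-order start: the pace in charges did not follow the solid charged. At blue's early pace a grey charge came to 4.55 min, and I called this estimate, the time to turn a grey charge into products at that pace, the clearing time. The asked time is 11.0 clearing times, so I placed grey on its plateau.

**The forecast.** It gave 46.8% target (45.3% to 48.3%) and 53.8% side product (52.3% to 55.3%), holding that “50 min simply lies on its plateau”.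

**The result.** The grey flask gave 47.0% target and 53.0% side product.

    starting material + dissolved gas → target (k = 0.439 M⁻¹ s⁻¹)
    2 starting material → self-condensation product (k = 3.01 × 10⁻⁵ M⁻¹ s⁻¹)
    gas phase ⇌ dissolved gas, rate k3*(csat - [dissolved gas]) (kL = 0.214 s⁻¹)
    solid substrate ⇌ starting material, rate k4*(cs4 - [starting material]) while solid is left; crystals form when [starting material] > cs4 (solubility = 0.190 M, k = 0.0130 s⁻¹)
    starting material → side product (k = 0.00688 s⁻¹)

**Counted times.** The height of the grey flask's target plateau comes from the path from starting material to side product: without it, target reached 99.9%. A reading moved early takes the grey flask out of the forecast's range: just past one clearing time, at 5.00 min, it held 48.4% side product, below the low end of 52.3%. The same flask read at 30 min, 6.59 clearing times in, held 47.0% target and 53.0% side product.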